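in all of them: substrate 0.30 M
- west: first nucleophile 0.87 equiv (fed, over 12 h); second nucleophile 0.60 equiv; run made earlier; the fed solution adds 0.50 times the starting volume
- north: first nucleophile 2 equiv (fed, over 12 h); second nucleophile 0.60 equiv; run made earlier; the fed solution adds 0.50 times the starting volume
- flask: first nucleophile 1.30 equiv (fed, over 12 h); second nucleophile 0.600 equiv; the fed solution adds 0.50 times the starting volume; time 40 h

| run | time / h | target / % | substrate / % |
|---|---|---|---|
| west | 10.0 | 2.7 | 86.6 |
| west | 12.0 | 3.4 | 84.2 |
| west | 15.0 | 5.5 | 80.6 |
| west | 20.0 | 6.9 | 75.1 |
| west | 25.0 | 9.0 | 69.9 |
| north | 10.0 | 5.3 | 86.0 |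
| north | 12.0 | 6.5 | 83.4 |
| north | 15.0 | 8.8 | 80.0 |
| north | 20.0 | 11.4 | 74.3 |
| north | 25.0 | 14.0 | 68.7 |

(each reading ± 0.3 percentage points)

- target is meant together with its idle adduct and crystals
- every charge counts on the volume at the start, and the solution that is fed holds the whole dose
- solid, in amounts per volume of the solution: crystals
- steps under discussion: substrate <-> intermediate; crystals <-> target; second nucleophile + intermediate -> other capture product; first nucleophile + intermediate -> target; second nucleophile + target <-> idle adduct; target -> over-reaction product

- time up to 40 h at which target stands highest
- the amount of target, in percent of the substrate charged, at that time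

If I lay the two runs side by side, substrate goes at nearly one pace: at 25.0 h west holds 69.9% and north 68.7%, though north got 2 equiv of first nucleophile against 0.87 equiv. Target does differ, 9.0% against 14.0%, so I read the nucleophiles as dividing what the substrate gives. West's substrate column gives a first-order loss of 0.0143 h⁻¹.

From the end of the feed to the last reading, west gains 39.2% of target per substrate lost, and north 51.0%. I set that share to c(first nucleophile) / (c(first nucleophile) + S·c(second nucleophile)), taking the concentrations at their charges. West gives S = 2.25: this capture ratio, how many times faster second nucleophile takes the intermediate than first nucleophile at equal concentration, is a selectivity factor. North, with more target standing to lose, reads 3.20, so I keep west's value.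

For the flask, the charges give a share of 49.0%. Substrate falls from 84.2% at the end of the feed to 56.4% at 40 h. Starting from 4.58% of target, interpolated between the runs, I reach 18.2%, a figure built on net readings of target. No run shows target turning down, so I put the peak at the end.

The forecast says 40 h and 17.5% (range 15% to 20%), a little below my figure, holding that “target is still climbing and the best time is the end of the run”.

The flask peaks at 40.0 h with 14.5%.

    substrate ⇌ intermediate (K = 0.0270, k = 2.80 × 10⁻⁴ min⁻¹)
    crystals ⇌ target, rate k2*(cs2 - [target]) while solid is left; crystals form when [target] > cs2 (solubility = 0.110 M, k = 0.00540 min⁻¹)
    second nucleophile + intermediate → other capture product (k = 0.340 L mol⁻¹ min⁻¹)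
    first nucleophile + intermediate → target (k = 0.170 L mol⁻¹ min⁻¹)
    second nucleophile + target ⇌ idle adduct, settled at all times (K = 4.40 L mol⁻¹)
    target → over-reaction product (k = 5.20 × 10⁻⁴ min⁻¹)

At 40.0 h, S with the flask's remaining amounts gives 0.722 for intermediate going to other capture product over going to target; the computed ratio is 0.64. My figure stands 3.7 percentage points above the result, and the flask then holds 7.46% of over-reaction product. In the neighbour flask with 2.40 equiv of second nucleophile, S gives a share of 19.4%; there, target plus over-reaction product make 18.7% of the substrate used, and target stands at 7.19%.

(The data are calculated for substances that don't exist, noise included.)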